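**Plan**

1. Numbering: the chain runs from C1 (alkyne CH) to C15 (CH3). The oxolane is O–C6–C7–C8–C9 and the oxocane is O–C7–C8–C9–C10–C11–C12–C13.
2. Retrosynthesis: (i) C2–C3 and then the C3=C4 alkene are cut back to a propargyl group on C6. (ii) In one operation the oxolane O–C9 bond, the C10–OAc bond, the oxocane O–C13 bond and C12–Br are cut and the oxocane oxygen is reconnected to C10. This unravels the bicycle to a monocyclic 2,3,5-trisubstituted oxolane (ring O on C7 and C10, acetate on C9, (E)-pent-2-enyl on C10, free C6 hydroxyl). (iii) C5–C6, then O–C7 of that oxolane, then C7–C8 and C11–C12 are cut back to a C4 bis-epoxide.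
3. Enabling feature: the oxocane oxygen is 1,4 to C10, so the oxocane is a ring-expanded C7–C10 oxolane. The vicinal C9–O/C10–OAc pair is a masked 2-methyl-1,3-dioxolan-2-ylium ion across C9–C10. The C6 oxygen is 1,4 to C9. The trans Br/Et pair on C12/C13 next to the ring oxygen marks anti bromoetherification of an E-alkene.
4. Forward order: two epoxide openings join the chain (C11–C12, then C7–C8). The first oxolane (O, C7–C10) is closed by cobalt-catalysed aerobic cyclisation. C5–C6 is added by propargylation. The cascade then builds the oxocane and the final oxolane, and the enyne is completed last.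
5. Stereochemistry: C9 and C10 come from (2S,2'S)-2,2'-bioxirane and are both inverted stereospecifically in the cascade. C7 comes from the trans-selective cyclisation and C6 from catalyst-controlled propargylation. C12/C13 come from anti addition to the E-alkene on the convex face of a bicyclic oxonium ion. The E-enyne comes from syn hydrozirconation and stereoretentive coupling.

Key step: step 9

Remark: (2S,2'S)-2,2'-bioxirane is taken as purchased enantiopure. The (S)-enantiomer of the phosphoric acid in step 8 is assumed to be the one that directs attack to the Si face of the aldehyde (otherwise its antipode is used).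

**Route**

Step 1
Reactants: 1 but-1-yne; 2 (2S,2'S)-2,2'-bioxirane
Product: 5 (1S,3E)-1-[(2S)-oxiran-2-yl]hex-3-en-1-ol, via butenyl(diisobutyl)alane 3 (not isolated), via lithium butenylalanate 4 (not isolated)
Conditions: i-Bu2AlH, hexane, 50 °C; n-BuLi, THF, −78 °C; then 2 (3 equiv), THF, −78 to 0 °C; aq. Rochelle salt
Reagents that add atoms: none
Why: Syn hydroalumination gives the (E)-alkenylalane, and its ate complex transfers the alkenyl group with retention to a terminal epoxide carbon (SN2 epoxide opening); the C2-symmetric bis-epoxide in excess limits double opening, the aluminium-bound alkoxide does not undergo Payne rearrangement, and C9/C10 are carried over unchanged from 2.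

Step 2
Reactants: 5 (1S,3E)-1-[(2S)-oxiran-2-yl]hex-3-en-1-ol
Product: 6 triethyl{[(1S,3E)-1-[(2S)-oxiran-2-yl]hex-3-en-1-yl]oxy}silane
Conditions: Et3SiCl, imidazole, CH2Cl2, 0 °C
Reagents that add atoms: chlorotriethylsilane, CC[Si](Cl)(CC)CC
Why: Standard silylation of a secondary alcohol; the C10 oxygen is masked so that the next alkoxide formed (C9) can be acetylated selectively.

Step 3
Reactants: 6 triethyl{[(1S,3E)-1-[(2S)-oxiran-2-yl]hex-3-en-1-yl]oxy}silane
Product: 7 (4S,5S,7E)-5-[(triethylsilyl)oxy]deca-1,7-dien-4-ol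
Conditions: CH2=CHMgBr, CuI (10 mol %), THF, −40 to −10 °C; aq. NH4Cl, cold
Reagents that add atoms: vinylmagnesium bromide, C=C[Mg]Br
Why: Copper-catalysed Grignard opening of a terminal epoxide occurs at the CH2 carbon (SN2), so the C9 stereocentre is untouched; a cold quench avoids 1,2-silyl migration.

Step 4
Reactants: 7 (4S,5S,7E)-5-[(triethylsilyl)oxy]deca-1,7-dien-4-ol
Product: 8 (4S,5S,7E)-5-[(triethylsilyl)oxy]deca-1,7-dien-4-yl acetate
Conditions: Ac2O, pyridine, DMAP (cat.), CH2Cl2, rt
Reagents that add atoms: acetic anhydride, CC(=O)OC(C)=O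
Why: Routine DMAP-catalysed acetylation; this acetate is the group that later opens the oxonium ion and ends up on C10 of the target.

Step 5
Reactants: 8 (4S,5S,7E)-5-[(triethylsilyl)oxy]deca-1,7-dien-4-yl acetate
Product: 9 (4S,5S,7E)-5-hydroxydeca-1,7-dien-4-yl acetate
Conditions: PPTS (cat.), MeOH, 0 °C
Reagents that add atoms: none
Why: Acid-catalysed methanolysis removes the triethylsilyl ether while the acetate is stable; mild acid and low temperature keep acyl migration slow.

Step 6
Reactants: 9 (4S,5S,7E)-5-hydroxydeca-1,7-dien-4-yl acetate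
Product: 10 [(2S,3S,5R)-5-(hydroxymethyl)-2-[(2E)-pent-2-en-1-yl]oxolan-3-yl] acetate
Conditions: Co(modp)2 (10 mol %, divalent cobalt; modp = 1-morpholinocarbamoyl-4,4-dimethylpentane-1,3-dionate), O2 (1 atm), t-BuOOH (10 mol %), i-PrOH, 55 °C
Reagents that add atoms: dioxygen, O=O
Why: Mukaiyama aerobic oxidative cyclisation of a pent-4-en-1-ol: the C10 hydroxyl adds 5-exo to the terminal alkene and the C6 radical is trapped by O2, giving the 2,5-trans oxolane (C7) because the C10 substituent sits pseudo-equatorial in the cyclisation transition state; only the C10 hydroxyl is free and only the terminal alkene is placed for 5-exo closure.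

Step 7
Reactants: 10 [(2S,3S,5R)-5-(hydroxymethyl)-2-[(2E)-pent-2-en-1-yl]oxolan-3-yl] acetate
Product: 11 [(2S,3S,5R)-5-formyl-2-[(2E)-pent-2-en-1-yl]oxolan-3-yl] acetate
Conditions: Dess–Martin periodinane, CH2Cl2, 0 °C to rt; used crude
Reagents that add atoms: none
Why: Dess–Martin oxidation of a primary alcohol under near-neutral conditions leaves the α-alkoxy stereocentre (C7), the acetate and the alkene intact.

Step 8
Reactants: 11 [(2S,3S,5R)-5-formyl-2-[(2E)-pent-2-en-1-yl]oxolan-3-yl] acetate
Product: 12 [(2S,3S,5R)-5-[(1S)-1-hydroxybut-3-yn-1-yl]-2-[(2E)-pent-2-en-1-yl]oxolan-3-yl] acetate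
Conditions: allenylboronic acid pinacol ester (1.5 equiv), (S)-3,3'-bis(2,4,6-triisopropylphenyl)-1,1'-binaphthyl-2,2'-diyl hydrogen phosphate (10 mol %), 4 Å MS, toluene, 0 °C to rt; aqueous work-up
Reagents that add atoms: 4,4,5,5-tetramethyl-2-(propa-1,2-dien-1-yl)-1,3,2-dioxaborolane, C=C=CB1OC(C)(C)C(C)(C)O1
Why: Chiral-phosphoric-acid-catalysed propargylation: the allenylboronate adds through a closed six-membered transition state to give only the homopropargylic alcohol; the catalyst directs attack to the Si face, which is also the Felkin–Anh face of the α-alkoxy aldehyde, and so sets (6S).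

Step 9
Reactants: 12 [(2S,3S,5R)-5-[(1S)-1-hydroxybut-3-yn-1-yl]-2-[(2E)-pent-2-en-1-yl]oxolan-3-yl] acetate
Product: 15 [(1R,3R,4S,6R,7R,9S)-4-bromo-3-ethyl-9-(prop-2-yn-1-yl)-2,8-dioxabicyclo[5.2.1]decan-6-yl] acetate, via bicyclic bromo-oxonium ion 13 (not isolated), via oxocane-fused dioxolanylium ion 14 (not isolated)
Conditions: Et2SBr·SbCl5Br (BDSB, 1.1 equiv), 2,6-di-tert-butyl-4-methylpyridine (1.2 equiv), MeNO2, −25 to 0 °C; aq. Na2SO3/NaHCO3
Reagents that add atoms: bromodiethylsulfonium bromopentachloroantimonate, CC[S+](Br)CC.Cl[Sb-](Cl)(Cl)(Cl)(Cl)Br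
Why: Proposed new method: BDSB transfers Br+ to the (E)-C12=C13 alkene, the oxolane oxygen adds 5-endo at C13 to give the cis-fused bicyclic oxonium ion 13, the carbonyl oxygen of the vicinal C9 acetate then opens 13 at C10 from the rear (which cleaves the shared O–C10 bond, expands the oxolane to the oxocane and leaves the 2-methyl-1,3-dioxolan-2-ylium ion 14), and the free C6 hydroxyl opens 14 at C9 from the rear to close the second oxolane and leave the acetate on C10. The closest known reactions are the bromonium-induced ring-expanding bromoetherification of 2-(alk-2-enyl)oxolanes in which a neighbouring tert-butyl carbonate opens the oxonium ion to an oxocane-fused cyclic carbonate, and the Lewis-acid-promoted cyclisation of triol orthoacetates in which a hydroxyl opens an acetoxonium ion to an oxolane with a vicinal acetate; an acetate as the opening group and the merger of both events in one flask are not documented. Modes of closure: bromooxolane ring of 13, 5-endo-trig; dioxolanylium ring of 14, 5-exo-tet at C10; oxocane, by ring expansion (fragmentation of the bicyclic oxonium ion), not by direct closure; final oxolane, 5-exo-tet at C9. C12 and C13 are set by anti addition across the E-alkene (trans Br/Et) on the alkene face that puts the ethyl group on the convex side of the cis-fused oxonium ion, trans to C9 across the new ring, as directed by C10; C10 and C9 are each set by one stereospecific SN2 inversion of the centres inherited from the bis-epoxide, so that the cis C9–O/C10–C11 arrangement of 12 becomes the (9R,10R) pattern of the target; C6 and C7 are not touched. The step needs attack of Br+ on the 1,2-dialkyl alkene and not on the terminal alkyne (the alkene is far more nucleophilic), opening of 13 only at C10 (only the vicinal acetate can reach the rear of an oxonium carbon through a five-membered transition state, whereas the C6 hydroxyl, tied to the same ring, cannot reach the rear of C10 and is kept unacylated so that it cannot open C7), and 5-exo capture of 14 at C9 in preference to 6-endo capture at C10. The hindered pyridine takes up the proton set free, so that the acid cannot re-ionise the product through its acetate.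

Step 10
Reactants: 15 [(1R,3R,4S,6R,7R,9S)-4-bromo-3-ethyl-9-(prop-2-yn-1-yl)-2,8-dioxabicyclo[5.2.1]decan-6-yl] acetate
Product: 17 [(1R,3R,4S,6R,7R,9S)-4-bromo-3-ethyl-9-[(2E)-3-iodoprop-2-en-1-yl]-2,8-dioxabicyclo[5.2.1]decan-6-yl] acetate, via alkenylzirconocene chloride 16 (not isolated)
Conditions: Cp2Zr(H)Cl (1.3 equiv), THF, rt, short reaction time; then I2, 0 °C
Reagents that add atoms: iodine, II
Why: Hydrozirconation of the terminal alkyne is syn and places zirconium on the terminal carbon; iodinolysis with retention gives the (E)-vinyl iodide, and the alkyne reacts faster than the acetate or the secondary bromide.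

Step 11
Reactants: 17 [(1R,3R,4S,6R,7R,9S)-4-bromo-3-ethyl-9-[(2E)-3-iodoprop-2-en-1-yl]-2,8-dioxabicyclo[5.2.1]decan-6-yl] acetate
Product: 18 [(1R,3R,4S,6R,7R,9S)-4-bromo-3-ethyl-9-[(2E)-pent-2-en-4-yn-1-yl]-2,8-dioxabicyclo[5.2.1]decan-6-yl] acetate
Conditions: HC≡CMgBr and ZnBr2 (gives HC≡CZnBr), Pd(PPh3)4 (5 mol %, zerovalent palladium), THF, rt
Reagents that add atoms: ethynylmagnesium bromide, C#C[Mg]Br (used as ethynylzinc bromide, C#C[Zn]Br)
Why: Negishi coupling of the alkenyl iodide with ethynylzinc bromide gives the terminal enyne with retention of the E geometry; oxidative addition to the C(sp2)–I bond is far faster than to the secondary alkyl bromide, and the neutral organozinc leaves the acetate alone.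

**Compound list**

1 | but-1-yne | CCC#C | starting material
2 | (2S,2'S)-2,2'-bioxirane | C1O[C@@H]1[C@@H]2CO2 | starting material
3 | (E)-but-1-enyl(diisobutyl)alane | CC/C=C/[Al](CC(C)C)CC(C)C | intermediate (not isolated)
4 | lithium (E)-but-1-enyl(butyl)(diisobutyl)aluminate | [Li+].CC/C=C/[Al-](CCCC)(CC(C)C)CC(C)C | intermediate (not isolated)
5 | (1S,3E)-1-[(2S)-oxiran-2-yl]hex-3-en-1-ol | CC/C=C/C[C@H](O)[C@@H]1CO1 | intermediate
6 | triethyl{[(1S,3E)-1-[(2S)-oxiran-2-yl]hex-3-en-1-yl]oxy}silane | CC/C=C/C[C@H](O[Si](CC)(CC)CC)[C@@H]1CO1 | intermediate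
7 | (4S,5S,7E)-5-[(triethylsilyl)oxy]deca-1,7-dien-4-ol | CC/C=C/C[C@H](O[Si](CC)(CC)CC)[C@@H](O)CC=C | intermediate
8 | (4S,5S,7E)-5-[(triethylsilyl)oxy]deca-1,7-dien-4-yl acetate | CC/C=C/C[C@H](O[Si](CC)(CC)CC)[C@@H](OC(C)=O)CC=C | intermediate
9 | (4S,5S,7E)-5-hydroxydeca-1,7-dien-4-yl acetate | CC/C=C/C[C@H](O)[C@@H](OC(C)=O)CC=C | intermediate
10 | [(2S,3S,5R)-5-(hydroxymethyl)-2-[(2E)-pent-2-en-1-yl]oxolan-3-yl] acetate | CC/C=C/C[C@@H]1O[C@H](C[C@@H]1OC(C)=O)CO | intermediate
11 | [(2S,3S,5R)-5-formyl-2-[(2E)-pent-2-en-1-yl]oxolan-3-yl] acetate | CC/C=C/C[C@@H]1O[C@H](C[C@@H]1OC(C)=O)C=O | intermediate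
12 | [(2S,3S,5R)-5-[(1S)-1-hydroxybut-3-yn-1-yl]-2-[(2E)-pent-2-en-1-yl]oxolan-3-yl] acetate | CC/C=C/C[C@@H]1O[C@H](C[C@@H]1OC(C)=O)[C@@H](O)CC#C | intermediate
13 | cis-fused 1-oxoniabicyclo[3.3.0]octane ion (oxonium O on C7, C10 and C13; Br on C12, acetate on C9) | CC[C@@H]1[C@@H](Br)C[C@@H]2[O+]1[C@H](C[C@@H]2OC(C)=O)[C@@H](O)CC#C | intermediate (not isolated)
14 | oxocane cis-fused at C9/C10 to a 2-methyl-1,3-dioxolan-2-ylium ion (Br on C12, free C6 hydroxyl) | CC[C@H]1O[C@H](C[C@@H]2OC(C)=[O+][C@@H]2C[C@@H]1Br)[C@@H](O)CC#C | intermediate (not isolated)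
15 | [(1R,3R,4S,6R,7R,9S)-4-bromo-3-ethyl-9-(prop-2-yn-1-yl)-2,8-dioxabicyclo[5.2.1]decan-6-yl] acetate | C#CC[C@@H]1O[C@@H]2C[C@H]1O[C@H](CC)[C@@H](Br)C[C@H]2OC(C)=O | intermediate
16 | (E)-alkenyl(chloro)zirconocene derived from 15 | Cl[Zr](C1C=CC=C1)(C1C=CC=C1)/C=C/C[C@@H]1O[C@@H]2C[C@H]1O[C@H](CC)[C@@H](Br)C[C@H]2OC(C)=O | intermediate (not isolated)
17 | [(1R,3R,4S,6R,7R,9S)-4-bromo-3-ethyl-9-[(2E)-3-iodoprop-2-en-1-yl]-2,8-dioxabicyclo[5.2.1]decan-6-yl] acetate | I/C=C/C[C@@H]1O[C@@H]2C[C@H]1O[C@H](CC)[C@@H](Br)C[C@H]2OC(C)=O | intermediate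
18 | [(1R,3R,4S,6R,7R,9S)-4-bromo-3-ethyl-9-[(2E)-pent-2-en-4-yn-1-yl]-2,8-dioxabicyclo[5.2.1]decan-6-yl] acetate | C#C/C=C/C[C@@H]1O[C@@H]2C[C@H]1O[C@H](CC)[C@@H](Br)C[C@H]2OC(C)=O | target

Total step count: 11
Longest linear sequence: 11 steps (from 1 and 2 to 18)

**Steps most likely to fail**

1. Step 9 (new method). The acetate may fail to open the oxonium ion cleanly, or the dioxolanylium ion may be captured by halide, or at C10, instead of by the C6 hydroxyl at C9. The fallback runs the same events as separate, individually precedented operations and sets out from alcohol 7. Boc2O and DMAP would give the tert-butyl carbonate F1, and PPTS in MeOH would free the C10 hydroxyl to give the hydroxy carbonate F2. The conditions of steps 6, 7 and 8 would then give the hydroxymethyl oxolane F3, the aldehyde F4 and the homopropargylic alcohol F5. BDSB in MeNO2 would effect the known ring-expanding bromoetherification, in which the carbonate carbonyl opens the oxonium ion and the tert-butyl group is lost, to give the oxocane-fused cyclic carbonate F6. K2CO3 in MeOH would cleave the carbonate to the triol F7. MeC(OMe)3 with PPTS would convert the cis-9,10-diol into the cyclic orthoacetate F8, and BF3·OEt2 would ionise it to the acetoxonium ion, which the C6 hydroxyl opens at C9 with inversion. This gives 15, where the route is rejoined.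

2. Step 8. Facial selectivity at C6 may be poor if catalyst control and substrate bias do not reinforce each other on this aldehyde. The fallback sets C6 by chelation control followed by SN2 inversion and sets out from aldehyde 11. Allenyltributylstannane with MgBr2·OEt2 in CH2Cl2 (chelate between the aldehyde oxygen and the ring oxygen) would give the (1R)-epimeric alcohol F9. Mitsunobu reaction with 4-nitrobenzoic acid, PPh3 and DIAD would invert C6 to the 4-nitrobenzoate F10. NaN3 in MeOH at 40 °C would cleave the 4-nitrobenzoate in the presence of the acetate and give 12.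

3. Step 10. Stoichiometric Cp2Zr(H)Cl may erode the acetate, or the iodide may form with incomplete regiocontrol. The fallback reverses the polarity of the enyne coupling and sets out from alkyne 15. Pinacolborane with catalytic Cp2Zr(H)Cl would hydroborate the alkyne to the (E)-alkenylboronate F11. Suzuki–Miyaura coupling with (bromoethynyl)triisopropylsilane, Pd(PPh3)4 (zerovalent palladium) and Ag2O would give the silyl enyne F12. TBAF buffered with AcOH would remove the silyl group and give 18 directly.

**Further compounds**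

F1 | step 9 | tert-butyl (4S,5S,7E)-5-[(triethylsilyl)oxy]deca-1,7-dien-4-yl carbonate | CC/C=C/C[C@H](O[Si](CC)(CC)CC)[C@@H](OC(=O)OC(C)(C)C)CC=C
F2 | step 9 | tert-butyl (4S,5S,7E)-5-hydroxydeca-1,7-dien-4-yl carbonate | CC/C=C/C[C@H](O)[C@@H](OC(=O)OC(C)(C)C)CC=C
F3 | step 9 | tert-butyl (2S,3S,5R)-5-(hydroxymethyl)-2-[(2E)-pent-2-en-1-yl]oxolan-3-yl carbonate | CC/C=C/C[C@@H]1O[C@H](C[C@@H]1OC(=O)OC(C)(C)C)CO
F4 | step 9 | tert-butyl (2S,3S,5R)-5-formyl-2-[(2E)-pent-2-en-1-yl]oxolan-3-yl carbonate | CC/C=C/C[C@@H]1O[C@H](C[C@@H]1OC(=O)OC(C)(C)C)C=O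
F5 | step 9 | tert-butyl (2S,3S,5R)-5-[(1S)-1-hydroxybut-3-yn-1-yl]-2-[(2E)-pent-2-en-1-yl]oxolan-3-yl carbonate | CC/C=C/C[C@@H]1O[C@H](C[C@@H]1OC(=O)OC(C)(C)C)[C@@H](O)CC#C
F6 | step 9 | oxocane cis-fused at C9/C10 to a 1,3-dioxolan-2-one (Br on C12, free C6 hydroxyl) | CC[C@H]1O[C@H](C[C@@H]2OC(=O)O[C@@H]2C[C@@H]1Br)[C@@H](O)CC#C
F7 | step 9 | (2R,3S,5R,6S,8R)-3-bromo-2-ethyl-8-[(1S)-1-hydroxybut-3-yn-1-yl]oxocane-5,6-diol | CC[C@H]1O[C@H](C[C@H](O)[C@H](O)C[C@@H]1Br)[C@@H](O)CC#C
F8 | step 9 | cyclic orthoacetate (2-methoxy-2-methyl-1,3-dioxolane) of F7 across C9/C10 | CC[C@H]1O[C@H](C[C@@H]2OC(C)(OC)O[C@@H]2C[C@@H]1Br)[C@@H](O)CC#C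
F9 | step 8 | [(2S,3S,5R)-5-[(1R)-1-hydroxybut-3-yn-1-yl]-2-[(2E)-pent-2-en-1-yl]oxolan-3-yl] acetate | CC/C=C/C[C@@H]1O[C@H](C[C@@H]1OC(C)=O)[C@H](O)CC#C
F10 | step 8 | (1S)-1-[(2R,4S,5S)-4-acetoxy-5-[(2E)-pent-2-en-1-yl]oxolan-2-yl]but-3-yn-1-yl 4-nitrobenzoate | CC/C=C/C[C@@H]1O[C@H](C[C@@H]1OC(C)=O)[C@@H](OC(=O)c1ccc(cc1)[N+](=O)[O-])CC#C
F11 | step 10 | (E)-alkenylboronic acid pinacol ester derived from 15 | CC1(C)OB(OC1(C)C)/C=C/C[C@@H]2O[C@@H]3C[C@H]2O[C@H](CC)[C@@H](Br)C[C@H]3OC(C)=O
F12 | step 10 | triisopropylsilyl-capped (E)-enyne corresponding to 18 | CC(C)[Si](C(C)C)(C(C)C)C#C/C=C/C[C@@H]1O[C@@H]2C[C@H]1O[C@H](CC)[C@@H](Br)C[C@H]2OC(C)=O
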